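**Assumptions.** The target SMILES has no stereocentres (the CMe2 carbon is not stereogenic), so it is a single achiral compound and no enantiocontrol is needed. All rings are purchased or already present, so no ring is built. Indole-7-Bpin, bromanilic acid, indole, MeI, TBSCl and prenyl bromide are treated as commercially available. Simple reagents are not numbered; their SMILES are given in the reagent lines.

**Retrosynthesis**
1. The target is the T3‑OH, tri‑O‑methyl ether of the bis(indol‑3‑yl)hydroquinone 9. The OH/OMe differentiation comes from TBS protection of the less hindered OH, methylation of the hindered OH, then desilylation.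
2. Hydroquinone 9 comes from dithionite reduction of the asterriquinone‑type quinone 8.
3. Quinone 8 comes from two successive indol‑3‑ylmagnesium addition–elimination reactions on 2,5‑dibromo‑3,6‑dimethoxybenzoquinone (6). The hindered 2‑reverse‑prenylindole (2) goes first and 7‑prenylindole (4) second.
4. Indole 2 comes from indole by C2 reverse‑prenylation via the 3‑chloroindolenine. Indole 4 comes from indole‑7‑Bpin by Pd allyl–aryl coupling. Quinone 6 comes from bromanilic acid.

**Step 1**
Reactants: 1 (indole)
Product: 2 (2‑(2‑methylbut‑3‑en‑2‑yl)‑1H‑indole)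
Conditions: t‑BuOCl, Et3N, THF, –78 °C; then prenyl‑9‑BBN, –78 °C → rt
Reagents that add atoms: prenyl‑9‑BBN, CC(C)=CCB1C2CCCC1CCC2, adds the C5H9 unit. t‑BuOCl (CC(C)(C)OCl) is only the oxidant and no Cl is retained.
Why: Danishefsky‑type C2 reverse‑prenylation. The 3‑chloroindolenine is attacked at C2 by the allylborane through a six‑membered transition state with allylic transposition, which gives the CMe2 quaternary centre. Loss of HCl then restores the indole. No stereocentre is formed.

**Step 2**
Reactants: 3 (1H‑indol‑7‑yl pinacol boronate)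
Product: 4 (7‑(3‑methylbut‑2‑en‑1‑yl)‑1H‑indole)
Conditions: prenyl bromide, Pd(PPh3)4 (5 mol%), K2CO3, THF/H2O, 65 °C
Reagents that add atoms: prenyl bromide, CC(C)=CCBr, adds the prenyl group.
Why: Suzuki–Miyaura allyl–aryl coupling. Reductive elimination from the π‑allyl‑Pd at the less substituted terminus gives the linear (normal) prenyl group. No stereocentre is formed.

**Step 3**
Reactants: 5 (bromanilic acid)
Product: 6 (2,5‑dibromo‑3,6‑dimethoxy‑1,4‑benzoquinone)
Conditions: MeI, Ag2O, CHCl3, rt → 50 °C, dark
Reagents that add atoms: MeI, CI, adds two CH3 groups.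
Why: Ag2O/MeI O‑methylation of the acidic vinylogous‑acid OH groups. The product is a symmetric electrophile with two vinylic C–Br bonds. No stereocentre is formed.

**Step 4**
Reactants: 2, 6
Product: 7 (2‑bromo‑5‑(2‑reverse‑prenylindol‑3‑yl)‑3,6‑dimethoxy‑1,4‑benzoquinone)
Conditions: 2 + EtMgBr, THF, 0 °C (forms the indolyl‑MgBr); add to 6 (2 equiv), THF, –78 °C → rt
Reagents that add atoms: none (EtMgBr only deprotonates the indole N–H)
Why: Addition–elimination (SNV) at a C–Br of the haloquinone by the C3 carbon of the indolylmagnesium halide. Excess 6 favours mono‑substitution, and the hindered indole goes on first, at the more electrophilic dibromide. No stereocentre is formed.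

**Step 5**
Reactants: 7, 4
Product: 8 (2‑(2‑reverse‑prenylindol‑3‑yl)‑5‑(7‑prenylindol‑3‑yl)‑3,6‑dimethoxy‑1,4‑benzoquinone)
Conditions: 4 (3 equiv) + EtMgBr (3 equiv), THF, 0 °C; add 7, 0 → 50 °C
Reagents that add atoms: none
Why: A second SNV displacement of the remaining bromide. The extra equivalents cover deprotonation of the N–H of 7. No stereocentre is formed.

**Step 6**
Reactants: 8
Product: 9 (2,5‑bis(indolyl)‑3,6‑dimethoxyhydroquinone: OH flanked by indole 2 and OMe, and OH flanked by indole 4 and OMe)
Conditions: Na2S2O4, THF/H2O, rt, 15 min; extract and use immediately under Ar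
Reagents that add atoms: none (only H is added)
Why: Dithionite reduction of the quinone to the hydroquinone. The alkenes, indoles and OMe groups are untouched. No stereocentre is formed.

**Step 7**
Reactants: 9
Product: 10 (mono‑TBS ether on the OH adjacent to the 7‑prenylindole)
Conditions: TBSCl (1.0 equiv), imidazole, DMF, 0 °C → rt, Ar
Reagents that add atoms: TBSCl, CC(C)(C)[Si](C)(C)Cl, adds the TBS group.
Why: Sterically controlled silylation. The OH next to the plain indol‑3‑yl (C2–H) is more accessible than the OH next to the indole bearing the C2 quaternary dimethylallyl group, so the desired OH is silylated. No stereocentre is formed.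

**Step 8**
Reactants: 10
Product: 11 (T6‑OMe, T3‑OTBS bis‑indolyl tetra‑oxygenated benzene)
Conditions: MeI, K2CO3, acetone, 45 °C
Reagents that add atoms: MeI, CI, adds CH3.
Why: Williamson O‑methylation of the only free phenol. K2CO3 does not deprotonate the indole N–H, so N‑methylation is avoided. No stereocentre is formed.

**Step 9**
Reactants: 11
Product: 12 (asterriquinol H)
Conditions: TBAF, AcOH (buffer), THF, 0 °C, 30 min
Reagents that add atoms: none (the TBS group is removed and only H is added)
Why: Fluoride desilylation of the aryl silyl ether, leaving the OMe groups, prenyl and reverse‑prenyl alkenes and indole N–H intact. The product is the target, which has no stereocentres.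

**Check of the final structure.** Compound 12 has a central benzene bearing indole 2 (at C3 of the indole, reverse‑prenyl at C2), then OMe, then OH, then indole 4 (7‑prenylindol‑3‑yl), then OMe, then OMe. This matches the target SMILES. Each step's product follows from its reactants with all atoms accounted for. No stereocentres exist, so none can be scrambled.

**Compound list**
1 | indole | c1ccc2[nH]ccc2c1 | starting material
2 | 2‑(2‑methylbut‑3‑en‑2‑yl)‑1H‑indole | C=CC(C)(C)c1cc2ccccc2[nH]1 | intermediate
3 | 1H‑indol‑7‑ylboronic acid pinacol ester | CC1(C)OB(OC1(C)C)c1cccc2cc[nH]c12 | starting material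
4 | 7‑(3‑methylbut‑2‑en‑1‑yl)‑1H‑indole | CC(C)=CCc1cccc2cc[nH]c12 | intermediate
5 | 2,5‑dibromo‑3,6‑dihydroxy‑1,4‑benzoquinone (bromanilic acid) | O=C1C(O)=C(Br)C(=O)C(O)=C1Br | starting material
6 | 2,5‑dibromo‑3,6‑dimethoxy‑1,4‑benzoquinone | O=C1C(Br)=C(OC)C(=O)C(Br)=C1OC | intermediate
7 | 2‑bromo‑5‑(2‑(2‑methylbut‑3‑en‑2‑yl)‑1H‑indol‑3‑yl)‑3,6‑dimethoxy‑1,4‑benzoquinone | O=C1C(Br)=C(OC)C(=O)C(c2c(C(C)(C)C=C)[nH]c3ccccc23)=C1OC | intermediate
8 | 2‑(2‑reverse‑prenylindol‑3‑yl)‑5‑(7‑prenylindol‑3‑yl)‑3,6‑dimethoxy‑1,4‑benzoquinone | O=C1C(c2c(C(C)(C)C=C)[nH]c3ccccc23)=C(OC)C(=O)C(c2c[nH]c3c(CC=C(C)C)cccc23)=C1OC | intermediate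
9 | corresponding 1,4‑dihydroxy‑2,5‑bis(indolyl)‑3,6‑dimethoxybenzene | Oc1c(-c2c(C(C)(C)C=C)[nH]c3ccccc23)c(OC)c(O)c(-c2c[nH]c3c(CC=C(C)C)cccc23)c1OC | intermediate
10 | mono‑TBS ether of 9 (OTBS next to the 7‑prenylindole) | Oc1c(-c2c(C(C)(C)C=C)[nH]c3ccccc23)c(OC)c(O[Si](C)(C)C(C)(C)C)c(-c2c[nH]c3c(CC=C(C)C)cccc23)c1OC | intermediate
11 | methyl ether of 10 | COc1c(-c2c(C(C)(C)C=C)[nH]c3ccccc23)c(OC)c(O[Si](C)(C)C(C)(C)C)c(-c2c[nH]c3c(CC=C(C)C)cccc23)c1OC | intermediate
12 | asterriquinol H | COc1c(-c2c(C(C)(C)C=C)[nH]c3ccccc23)c(OC)c(O)c(-c2c[nH]c3c(CC=C(C)C)cccc23)c1OC | target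

**Total steps:** 9. **Longest linear sequence:** 7 (bromanilic acid → 6 → 7 → 8 → 9 → 10 → 11 → 12).

**Three steps most likely to fail**
1. **Step 7 (regioselective mono‑silylation).** The steric difference between the two OH groups may give only a modest ratio of regioisomers. Fallback: change the approach and use a regiodefined core. Brominate 2,4,5‑trimethoxyphenol ortho to the OH, then Suzuki‑couple it with an N‑protected 7‑prenylindol‑3‑yl‑Bpin. Oxidise the product with PIDA/MeOH to the quinone monoketal, add 2‑reverse‑prenylindole under mild acid (Kita‑type), and remove the N‑protecting group.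
2. **Step 5 (second Grignard addition to the deactivated, N‑magnesiated bromoquinone 7).** This may give low conversion or carbonyl attack. Fallback: replace the Grignard with a Pd‑catalysed Suzuki coupling of bromoquinone 7 and N‑Boc‑7‑prenylindol‑3‑yl pinacol boronate, then remove the Boc group.
3. **Step 1 (C2 reverse‑prenylation of unsubstituted indole).** The unsubstituted 3‑chloroindolenine is unstable. Fallback: N‑protect indole and lithiate at C2. Transmetalate to Zn/Cu and allylate with prenyl bromide under SN2′ control to give the 1,1‑dimethylallyl group, then deprotect.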